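**Retrosynthetic overview**

- The strategy rests on ring B: five contiguous substituted positions, C1' (bond to C2 of ring C), C2' (prenyl), C3' and C4' (the carbon and the oxygen of the fused dihydropyran) and C5' (OH). This maps onto a 2-pyrone: pyrone C6 becomes C1', the two alkyne carbons become C2' and C3', pyrone C3–O becomes C4'–O, and C4–O becomes C5'–O.
- Last cuts: the three MOM groups, then ring C by Algar–Flynn–Oyamada closure of chalcone 22, which divides into ring B aldehyde 16 and ring A ketone 21. The C8 1,1-dimethylallyl group of 21 comes from a Claisen shift on the symmetric prenyl ether 18.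
- Key cut: ring B and the dihydropyran of ester 14 open together to pyrone 12 (two C–C bonds, with CO2 put back).
- Pyrone 12: the hindered C3–O ether bond is made by carbenoid O–H insertion of diazo dione 10 into tertiary alcohol 4. Pyrone 9 comes from dioxinone 5 and dimethyl oxalate 6, and alcohol 4 from ester 1 and prenyl bromide 3.
- Ring order: sacrificial pyrone ring (step 4), then dihydropyran and ring B together (step 8), ring A brought in intact, ring C last (step 15).

Key step: step 8

Remark: the target has no stereocentre; the stereocentres of the transient intermediates 13, 19 and 23 form as racemates and are destroyed in the same flask, and MOMCl is assumed to alkylate the 4-hydroxy-2-pyrone 11 at O4, as hard alkylating agents normally do.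

**Route**

Step 1
Reactants: 1 methyl pent-4-ynoate
Product: 2 2-methylhex-5-yn-2-ol
Conditions: MeMgBr (3.2 equiv), THF, 0 °C to rt; NH4Cl (aq)
Reagents that add atoms: methylmagnesium bromide, C[Mg]Br
Why: Double Grignard addition to the ester should give the tertiary alcohol, the excess reagent covering deprotonation of the terminal alkyne, which is restored on work-up.

Step 2
Reactants: 2 2-methylhex-5-yn-2-ol; 3 prenyl bromide (1-bromo-3-methylbut-2-ene)
Product: 4 2,9-dimethyldec-8-en-5-yn-2-ol
Conditions: CuI (10 mol%), Bu4NI (10 mol%), K2CO3, DMF, rt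
Reagents that add atoms: none
Why: Copper-acetylide allylation of a terminal alkyne should take place at the primary carbon of the allylic bromide to give the skipped enyne, and it tolerates the free tertiary hydroxyl.

Step 3
Reactants: 5 2,2,6-trimethyl-4H-1,3-dioxin-4-one; 6 dimethyl oxalate
Product: 7 methyl 3-(2,2-dimethyl-4-oxo-4H-1,3-dioxin-6-yl)-2-oxopropanoate
Conditions: LiN(SiMe3)2 (2.1 equiv), THF, −78 °C; then added to 6 (3 equiv), −78 to 0 °C; HCl (aq)
Reagents that add atoms: none
Why: Crossed Claisen condensation of the dienolate (deprotonated at the 6-methyl group) with the non-enolisable, highly electrophilic oxalate should acylate the γ-carbon, the second equivalent of base absorbing the acidity of the product and the excess oxalate suppressing double addition.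

Step 4
Reactants: 7 methyl 3-(2,2-dimethyl-4-oxo-4H-1,3-dioxin-6-yl)-2-oxopropanoate
Product: 9 methyl 4-hydroxy-2-oxo-2H-pyran-6-carboxylate, via acylketene 8 (not isolated)
Conditions: PhMe, 110 °C
Reagents that add atoms: none
Why: Dioxinone thermolysis (retro-[4+2] loss of acetone) should release an acylketene that only the enol oxygen of the α-keto ester can capture, so lactonisation can give nothing but the six-membered 4-hydroxy-2-pyrone.

Step 5
Reactants: 9 methyl 4-hydroxy-2-oxo-2H-pyran-6-carboxylate
Product: 10 methyl 3-diazo-2,4-dioxo-3,4-dihydro-2H-pyran-6-carboxylate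
Conditions: 4-acetamidobenzenesulfonyl azide, Et3N, MeCN, 0 °C to rt
Reagents that add atoms: 4-acetamidobenzenesulfonyl azide, CC(=O)Nc1ccc(cc1)S(=O)(=O)N=[N+]=[N-]
Why: Regitz diazo transfer should occur at C3, the only doubly activated carbon of the 1,3-dicarbonyl tautomer of the pyrone.

Step 6
Reactants: 10 methyl 3-diazo-2,4-dioxo-3,4-dihydro-2H-pyran-6-carboxylate; 4 2,9-dimethyldec-8-en-5-yn-2-ol
Product: 11 methyl 3-[(2,9-dimethyldec-8-en-5-yn-2-yl)oxy]-4-hydroxy-2-oxo-2H-pyran-6-carboxylate
Conditions: Rh2(OAc)4 (2 mol%), 4 (3 equiv, excess recovered), PhF, 70 °C, slow addition of 10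
Reagents that add atoms: none
Why: Rhodium-carbenoid O–H insertion (oxonium ylide, then proton shift and enolisation) should form the hindered tertiary alkyl–O–C3 bond without a carbocation or strong base, the excess alcohol outcompeting the internal alkyne, the trisubstituted alkene and the acidic product for the carbenoid.

Step 7
Reactants: 11 methyl 3-[(2,9-dimethyldec-8-en-5-yn-2-yl)oxy]-4-hydroxy-2-oxo-2H-pyran-6-carboxylate
Product: 12 methyl 3-[(2,9-dimethyldec-8-en-5-yn-2-yl)oxy]-4-(methoxymethoxy)-2-oxo-2H-pyran-6-carboxylate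
Conditions: MOMCl, i-Pr2NEt, CH2Cl2, 0 °C
Reagents that add atoms: chloromethyl methyl ether, COCCl
Why: O-alkylation of the vinylogous acid, the only acidic hydroxyl, under amine base should give the MOM ether without exposing the tertiary ether to acid.

Step 8
Reactants: 12 methyl 3-[(2,9-dimethyldec-8-en-5-yn-2-yl)oxy]-4-(methoxymethoxy)-2-oxo-2H-pyran-6-carboxylate
Product: 14 methyl 8-(methoxymethoxy)-2,2-dimethyl-5-(3-methylbut-2-enyl)chroman-6-carboxylate, via bridged lactone 13 (not isolated)
Conditions: 1,2-dichlorobenzene (0.02 M), BHT (cat.), 180 °C, sealed base-washed tube, Ar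
Reagents that add atoms: none
Why: On heating, the pyrone should react as a diene through C3 and C6 with the tethered alkyne in a thermal intramolecular [4+2] cycloaddition, and the 2-oxabicyclo[2.2.2]octadienone 13 should then lose CO2 by retro-[4+2] to give the benzene; the closest known reaction type is the intramolecular Diels–Alder reaction of 2-pyrones with tethered alkynes followed by decarboxylation. The dihydropyran closes as a six-membered ring in the fused (type 1) mode, its new bond running from pyrone C3 to the alkyne carbon at the end of the four-atom O–CMe2–CH2–CH2 tether, and ring B closes through the second bond, from the prenyl-bearing alkyne carbon to pyrone C6, and becomes aromatic on CO2 extrusion. The product has no stereocentre; the two bridgehead centres of 13 are tied to each other by the bicycle and vanish with CO2. The step needs regioselectivity and chemoselectivity: the short tether permits only the fused orientation, which places the prenyl group next to the ester-bearing carbon, and the trisubstituted alkene, a poor dienophile three atoms further out, cannot reach the diene. The geminal methyl groups bias the tether toward the folded conformer, and neutral, acid-free conditions should keep the tertiary alkyl ether and the MOM acetal intact.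

Step 9
Reactants: 14 methyl 8-(methoxymethoxy)-2,2-dimethyl-5-(3-methylbut-2-enyl)chroman-6-carboxylate
Product: 15 [8-(methoxymethoxy)-2,2-dimethyl-5-(3-methylbut-2-enyl)chroman-6-yl]methanol
Conditions: LiAlH4, THF, 0 °C
Reagents that add atoms: none
Why: Hydride reduction of the aryl ester should give the benzylic alcohol while the acetal, the ethers and the isolated alkene are inert.

Step 10
Reactants: 15 [8-(methoxymethoxy)-2,2-dimethyl-5-(3-methylbut-2-enyl)chroman-6-yl]methanol
Product: 16 8-(methoxymethoxy)-2,2-dimethyl-5-(3-methylbut-2-enyl)chroman-6-carbaldehyde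
Conditions: MnO2, CH2Cl2, rt
Reagents that add atoms: none
Why: Manganese dioxide oxidation is selective for the benzylic alcohol, stops at the aldehyde and leaves the prenyl alkene alone.

Step 11
Reactants: 17 1-(2,4,6-trihydroxyphenyl)ethanone; 3 prenyl bromide
Product: 18 1-[2,6-dihydroxy-4-(3-methylbut-2-enyloxy)phenyl]ethanone
Conditions: K2CO3 (1.1 equiv), 3 (1.0 equiv), acetone, rt
Reagents that add atoms: none
Why: Williamson etherification with one equivalent should occur at the C4 hydroxyl, the most acidic and the only one not hydrogen-bonded to the acetyl group.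

Step 12
Reactants: 18 1-[2,6-dihydroxy-4-(3-methylbut-2-enyloxy)phenyl]ethanone
Product: 20 1-[2,4,6-trihydroxy-3-(2-methylbut-3-en-2-yl)phenyl]ethanone, via ortho-dienone 19 (not isolated)
Conditions: PhNEt2, 185 °C, Ar
Reagents that add atoms: none
Why: The aromatic Claisen rearrangement ([3,3] shift) delivers the inverted 1,1-dimethylallyl group to an ortho carbon; the two ortho carbons are equivalent by symmetry and the para carbon is blocked by the acetyl group, so one product is expected after enolisation of the dienone.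

Step 13
Reactants: 20 1-[2,4,6-trihydroxy-3-(2-methylbut-3-en-2-yl)phenyl]ethanone
Product: 21 1-[2-hydroxy-4,6-bis(methoxymethoxy)-3-(2-methylbut-3-en-2-yl)phenyl]ethanone
Conditions: MOMCl (2.2 equiv), i-Pr2NEt, CH2Cl2, 0 °C to rt
Reagents that add atoms: chloromethyl methyl ether, COCCl
Why: Alkylation should take the non-chelated C4 hydroxyl and the less hindered C6 hydroxyl, leaving free and hydrogen-bonded the C2 hydroxyl flanked by the acetyl group and the quaternary carbon, which is the oxygen that must later become O1.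

Step 14
Reactants: 21 1-[2-hydroxy-4,6-bis(methoxymethoxy)-3-(2-methylbut-3-en-2-yl)phenyl]ethanone; 16 8-(methoxymethoxy)-2,2-dimethyl-5-(3-methylbut-2-enyl)chroman-6-carbaldehyde
Product: 22 (E)-1-[2-hydroxy-4,6-bis(methoxymethoxy)-3-(2-methylbut-3-en-2-yl)phenyl]-3-[8-(methoxymethoxy)-2,2-dimethyl-5-(3-methylbut-2-enyl)chroman-6-yl]prop-2-en-1-one
Conditions: KOH, EtOH–H2O, rt
Reagents that add atoms: none
Why: Claisen–Schmidt condensation of the methyl ketone with the non-enolisable aldehyde, followed by dehydration, should give the thermodynamically favoured E-enone.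

Step 15
Reactants: 22 the E-chalcone
Product: 24 3-hydroxy-5,7-bis(methoxymethoxy)-2-[8-(methoxymethoxy)-2,2-dimethyl-5-(3-methylbut-2-enyl)chroman-6-yl]-8-(2-methylbut-3-en-2-yl)chromen-4-one, via trans-dihydroflavonol 23 (not isolated)
Conditions: H2O2 (30% aq), NaOH, MeOH–THF, 0 °C to rt
Reagents that add atoms: hydrogen peroxide, OO
Why: In the Algar–Flynn–Oyamada reaction the phenoxide closes ring C on the β-carbon, the resulting enolate is hydroxylated by peroxide to the trans-dihydroflavonol, and this is dehydrogenated in the alkaline peroxide to the flavonol, while the isolated alkenes are inert to hydroperoxide anion.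

Step 16
Reactants: 24 the tris-MOM flavonol
Product: 25 Broussoflavonol E, 3,5,7-trihydroxy-2-[8-hydroxy-2,2-dimethyl-5-(3-methylbut-2-enyl)chroman-6-yl]-8-(2-methylbut-3-en-2-yl)chromen-4-one
Conditions: HCl (3 M aq), MeOH, 40 °C
Reagents that add atoms: none
Why: Acid-catalysed acetal exchange with methanol removes the three MOM groups; the ring B prenyl group has no ortho hydroxyl to cyclise onto and the terminal alkene of the 1,1-dimethylallyl group would need a secondary cation, so both should survive dilute acid at this temperature.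

**Compound list**

1 | methyl pent-4-ynoate | C#CCCC(=O)OC | starting material
2 | 2-methylhex-5-yn-2-ol | C#CCCC(C)(C)O | intermediate
3 | prenyl bromide (1-bromo-3-methylbut-2-ene) | CC(C)=CCBr | starting material
4 | 2,9-dimethyldec-8-en-5-yn-2-ol | CC(C)(O)CCC#CCC=C(C)C | intermediate
5 | 2,2,6-trimethyl-4H-1,3-dioxin-4-one | CC1=CC(=O)OC(C)(C)O1 | starting material
6 | dimethyl oxalate | COC(=O)C(=O)OC | starting material
7 | methyl 3-(2,2-dimethyl-4-oxo-4H-1,3-dioxin-6-yl)-2-oxopropanoate | COC(=O)C(=O)CC1=CC(=O)OC(C)(C)O1 | intermediate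
8 | methyl 2,4,6-trioxohex-5-enoate (acylketene) | COC(=O)C(=O)CC(=O)C=C=O | intermediate (not isolated)
9 | methyl 4-hydroxy-2-oxo-2H-pyran-6-carboxylate | COC(=O)C1=CC(O)=CC(=O)O1 | intermediate
10 | methyl 3-diazo-2,4-dioxo-3,4-dihydro-2H-pyran-6-carboxylate | COC(=O)C1=CC(=O)C(=[N+]=[N-])C(=O)O1 | intermediate
11 | methyl 3-[(2,9-dimethyldec-8-en-5-yn-2-yl)oxy]-4-hydroxy-2-oxo-2H-pyran-6-carboxylate | COC(=O)C1=CC(O)=C(OC(C)(C)CCC#CCC=C(C)C)C(=O)O1 | intermediate
12 | methyl 3-[(2,9-dimethyldec-8-en-5-yn-2-yl)oxy]-4-(methoxymethoxy)-2-oxo-2H-pyran-6-carboxylate | COCOC1=C(OC(C)(C)CCC#CCC=C(C)C)C(=O)OC(C(=O)OC)=C1 | intermediate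
13 | bridged lactone: 2-oxabicyclo[2.2.2]octa-5,7-dien-3-one whose bridgehead next to the ring oxygen carries CO2Me, whose other bridgehead carries the tether oxygen, one alkene bearing OMOM and the other shared with the new dihydropyran and bearing prenyl; racemic, one enantiomer drawn | COC(=O)[C@]12OC(=O)[C@@]3(OC(C)(C)CCC3=C1CC=C(C)C)C(OCOC)=C2 | intermediate (not isolated)
14 | methyl 8-(methoxymethoxy)-2,2-dimethyl-5-(3-methylbut-2-enyl)chroman-6-carboxylate | COC(=O)c1cc(OCOC)c2OC(C)(C)CCc2c1CC=C(C)C | intermediate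
15 | [8-(methoxymethoxy)-2,2-dimethyl-5-(3-methylbut-2-enyl)chroman-6-yl]methanol | OCc1cc(OCOC)c2OC(C)(C)CCc2c1CC=C(C)C | intermediate
16 | 8-(methoxymethoxy)-2,2-dimethyl-5-(3-methylbut-2-enyl)chroman-6-carbaldehyde | O=Cc1cc(OCOC)c2OC(C)(C)CCc2c1CC=C(C)C | intermediate
17 | 1-(2,4,6-trihydroxyphenyl)ethanone | CC(=O)c1c(O)cc(O)cc1O | starting material
18 | 1-[2,6-dihydroxy-4-(3-methylbut-2-enyloxy)phenyl]ethanone | CC(=O)c1c(O)cc(OCC=C(C)C)cc1O | intermediate
19 | 4-acetyl-3,5-dihydroxy-6-(2-methylbut-3-en-2-yl)cyclohexa-2,4-dien-1-one (ortho-dienone; racemic, one enantiomer drawn) | CC(=O)C1=C(O)[C@H](C(C)(C)C=C)C(=O)C=C1O | intermediate (not isolated)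
20 | 1-[2,4,6-trihydroxy-3-(2-methylbut-3-en-2-yl)phenyl]ethanone | CC(=O)c1c(O)cc(O)c(C(C)(C)C=C)c1O | intermediate
21 | 1-[2-hydroxy-4,6-bis(methoxymethoxy)-3-(2-methylbut-3-en-2-yl)phenyl]ethanone | CC(=O)c1c(OCOC)cc(OCOC)c(C(C)(C)C=C)c1O | intermediate
22 | (E)-1-[2-hydroxy-4,6-bis(methoxymethoxy)-3-(2-methylbut-3-en-2-yl)phenyl]-3-[8-(methoxymethoxy)-2,2-dimethyl-5-(3-methylbut-2-enyl)chroman-6-yl]prop-2-en-1-one | C=CC(C)(C)c1c(O)c(C(=O)/C=C/c2cc(OCOC)c3OC(C)(C)CCc3c2CC=C(C)C)c(OCOC)cc1OCOC | intermediate
23 | 2,3-trans-3-hydroxy-5,7-bis(methoxymethoxy)-2-[8-(methoxymethoxy)-2,2-dimethyl-5-(3-methylbut-2-enyl)chroman-6-yl]-8-(2-methylbut-3-en-2-yl)chroman-4-one (racemic, one enantiomer drawn) | O=C1c2c(OCOC)cc(OCOC)c(C(C)(C)C=C)c2O[C@@H](c2cc(OCOC)c3OC(C)(C)CCc3c2CC=C(C)C)[C@@H]1O | intermediate (not isolated)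
24 | 3-hydroxy-5,7-bis(methoxymethoxy)-2-[8-(methoxymethoxy)-2,2-dimethyl-5-(3-methylbut-2-enyl)chroman-6-yl]-8-(2-methylbut-3-en-2-yl)chromen-4-one | C=CC(C)(C)c1c(OCOC)cc(OCOC)c2c(=O)c(O)c(-c3cc(OCOC)c4c(c3CC=C(C)C)CCC(C)(C)O4)oc12 | intermediate
25 | Broussoflavonol E | C=CC(C)(C)c1c(O)cc(O)c2c(=O)c(O)c(-c3cc(O)c4c(c3CC=C(C)C)CCC(C)(C)O4)oc12 | target

**Step count and risks**

Total step count: 16. Longest linear sequence: 11 steps (5 to 25 through steps 3–10 and 14–16).

Steps most likely to fail:

1. Step 8. The cycloaddition may be too slow at temperatures the substrate tolerates, so that thermal elimination of the tertiary alkyl ether (loss of the tether) or decomposition of the pyrone overtakes ring formation. The fallback sets out from 11 and makes the diene electron-poor, so that it reacts with the alkyl-substituted alkyne in the inverse-electron-demand sense at lower temperature. Triflation of 11 with PhNTf2 and Et3N in CH2Cl2 should give methyl 3-[(2,9-dimethyldec-8-en-5-yn-2-yl)oxy]-2-oxo-4-(trifluoromethylsulfonyloxy)-2H-pyran-6-carboxylate F1. Heating F1 in toluene at 110–130 °C should lead through the bridged triflate lactone F2 to methyl 2,2-dimethyl-5-(3-methylbut-2-enyl)-8-(trifluoromethylsulfonyloxy)chroman-6-carboxylate F3. Cleavage of the triflate S–O bond with Et4NOH in dioxane at rt should give methyl 8-hydroxy-2,2-dimethyl-5-(3-methylbut-2-enyl)chroman-6-carboxylate F4, and MOMCl with i-Pr2NEt returns to the route at 14.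

2. Step 6. The carbenoid may be consumed by the internal alkyne or the prenyl alkene, by Wolff rearrangement, or by the acidic product before the hindered tertiary hydroxyl captures it. The fallback sets out from 10 and 4 and forms the ether by acid-catalysed tertiary alkylation instead. O–H insertion of 10 into water with Rh2(OAc)4 should give methyl 3,4-dihydroxy-2-oxo-2H-pyran-6-carboxylate F5. One equivalent of MOMCl with i-Pr2NEt should protect the more acidic 4-hydroxyl to give methyl 3-hydroxy-4-(methoxymethoxy)-2-oxo-2H-pyran-6-carboxylate F6. Alcohol 4 with Cl3CCN and catalytic DBU should give 2,9-dimethyldec-8-en-5-yn-2-yl 2,2,2-trichloroacetimidate F7. Alkylation of the 3-hydroxyl of F6 with F7 under catalytic BF3·OEt2 in cyclohexane–CH2Cl2 at −20 °C returns to the route at 12.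

3. Step 15. The hindered phenoxide may close through the α-carbon instead of the β-carbon, a five-membered closure to the aurone skeleton that a 6'-alkoxy group is known to favour, or may close too slowly. The fallback sets out from 21 and 14, bypasses steps 9, 10 and 14, and builds ring C before the 3-oxygen is introduced. Claisen condensation of the dianion of 21 with ester 14 (LiN(SiMe3)2, THF, −78 °C to rt) should give 1-[2-hydroxy-4,6-bis(methoxymethoxy)-3-(2-methylbut-3-en-2-yl)phenyl]-3-[8-(methoxymethoxy)-2,2-dimethyl-5-(3-methylbut-2-enyl)chroman-6-yl]propane-1,3-dione F8. Buffered cyclodehydration (NaOAc, AcOH, 90 °C) should give 5,7-bis(methoxymethoxy)-2-[8-(methoxymethoxy)-2,2-dimethyl-5-(3-methylbut-2-enyl)chroman-6-yl]-8-(2-methylbut-3-en-2-yl)chromen-4-one F9. Lithiation at C3 with LiN(i-Pr)2 at −78 °C, trapping with B(OMe)3 and oxidation with NaOH/H2O2 returns to the route at 24.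

**Further compounds**

F1 | step 8 | methyl 3-[(2,9-dimethyldec-8-en-5-yn-2-yl)oxy]-2-oxo-4-(trifluoromethylsulfonyloxy)-2H-pyran-6-carboxylate | COC(=O)C1=CC(OS(=O)(=O)C(F)(F)F)=C(OC(C)(C)CCC#CCC=C(C)C)C(=O)O1
F2 | step 8 | bridged triflate lactone (the analogue of 13 with OSO2CF3 in place of OMOM; racemic, one enantiomer drawn) | COC(=O)[C@]12OC(=O)[C@@]3(OC(C)(C)CCC3=C1CC=C(C)C)C(OS(=O)(=O)C(F)(F)F)=C2
F3 | step 8 | methyl 2,2-dimethyl-5-(3-methylbut-2-enyl)-8-(trifluoromethylsulfonyloxy)chroman-6-carboxylate | COC(=O)c1cc(OS(=O)(=O)C(F)(F)F)c2OC(C)(C)CCc2c1CC=C(C)C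
F4 | step 8 | methyl 8-hydroxy-2,2-dimethyl-5-(3-methylbut-2-enyl)chroman-6-carboxylate | COC(=O)c1cc(O)c2OC(C)(C)CCc2c1CC=C(C)C
F5 | step 6 | methyl 3,4-dihydroxy-2-oxo-2H-pyran-6-carboxylate | COC(=O)C1=CC(O)=C(O)C(=O)O1
F6 | step 6 | methyl 3-hydroxy-4-(methoxymethoxy)-2-oxo-2H-pyran-6-carboxylate | COCOC1=C(O)C(=O)OC(C(=O)OC)=C1
F7 | step 6 | 2,9-dimethyldec-8-en-5-yn-2-yl 2,2,2-trichloroacetimidate | CC(C)=CCC#CCCC(C)(C)OC(=N)C(Cl)(Cl)Cl
F8 | step 15 | 1-[2-hydroxy-4,6-bis(methoxymethoxy)-3-(2-methylbut-3-en-2-yl)phenyl]-3-[8-(methoxymethoxy)-2,2-dimethyl-5-(3-methylbut-2-enyl)chroman-6-yl]propane-1,3-dione | C=CC(C)(C)c1c(O)c(C(=O)CC(=O)c2cc(OCOC)c3OC(C)(C)CCc3c2CC=C(C)C)c(OCOC)cc1OCOC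
F9 | step 15 | 5,7-bis(methoxymethoxy)-2-[8-(methoxymethoxy)-2,2-dimethyl-5-(3-methylbut-2-enyl)chroman-6-yl]-8-(2-methylbut-3-en-2-yl)chromen-4-one | C=CC(C)(C)c1c(OCOC)cc(OCOC)c2c(=O)cc(-c3cc(OCOC)c4c(c3CC=C(C)C)CCC(C)(C)O4)oc12
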